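**Retrosynthetic overview**

- Feature: the butenolide (O–C6, C7=C11, C12=O, C13 on C11) is the cycloisomer of a 2,3-allenoic acid C6=C7=C11(C13)–C12O2H. Its carbon C7 carries C8 of the ten-membered carbocycle C1–C10, and C10 lies two carbons from C8, so C8=C9–C10=O can be a vinyl ketone acceptor for C7.
- 25 ⇐ 23 (C10 methylenation, C1 desilylation) ⇐ acyclic (Ra)-allenoic acid vinyl ketone 20. One palladium cascade makes O–C6 (butenolide, first ring) and then C7–C8 (ten-membered ring, second ring).
- 20 ⇐ (6S)-propargylic mesylate 17 (anti-SN2' carbonylation gives C11–C12 and the axis; the C10 carbinol is oxidised last) ⇐ (Z)-enal 13 + propargyl acetate 14 (C6–C7).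
- 13 ⇐ methyl ketone 4 + aldehyde 7 (aldol C1–C2, then C3 by reduction); 4 ⇐ butenolide 1, whose ring fixes the (Z)-C4=C5 alkene; 7 ⇐ (S)-but-3-ene-1,2-diol 5.

Key step: step 16

Numbering used throughout: C1 carbinol, C2, C3 acetoxy carbon, C4 methyl-bearing alkene carbon, C5, C6 lactone CH–O, C7 and C11 butenolide alkene, C12 lactone carbonyl, C13 acetoxymethyl, C8, C9, C10 (bearing exocyclic C14).

Remark on the chemistry: the target is (1R,3S,4Z,6R), so the C1 and C3 oxygens are 1,3-syn and C3 is set by a reduction that gives the syn isomer.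

Assumption: 1, 5 and 14 are taken as commercial.

Assumption: (R,R)-ProPhenol is taken as the antipode that sends the alkynyl group to the Re face of the aldehyde, which is the face the route needs.

**Step 1**
Reactants: 1 3-methylfuran-2(5H)-one
Product: 2 (2Z)-4-hydroxy-N-methoxy-N,2-dimethylbut-2-enamide
Conditions: MeNH(OMe)·HCl, AlMe3, CH2Cl2, 0 °C → rt; used crude
Reagents that add atoms: N,O-dimethylhydroxylamine hydrochloride, CNOC.Cl
Why: Lactone aminolysis by the aluminium amide (Weinreb amide formation) opens the ring without touching the alkene, so the cis relation of C3 and C6 in the ring becomes the (Z)-C4=C5 geometry.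

**Step 2**
Reactants: 2 (2Z)-4-hydroxy-N-methoxy-N,2-dimethylbut-2-enamide
Product: 3 (2Z)-N-methoxy-N,2-dimethyl-4-[(triethylsilyl)oxy]but-2-enamide
Conditions: TESCl, imidazole, CH2Cl2, 0 °C
Reagents that add atoms: chlorotriethylsilane, CC[Si](Cl)(CC)CC
Why: Silylation of the primary alcohol traps the hydroxy amide before it can relactonise and gives an ether that survives the Grignard and boron steps.

**Step 3**
Reactants: 3 (2Z)-N-methoxy-N,2-dimethyl-4-[(triethylsilyl)oxy]but-2-enamide
Product: 4 (3Z)-3-methyl-5-[(triethylsilyl)oxy]pent-3-en-2-one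
Conditions: MeMgBr, THF, −20 → 0 °C
Reagents that add atoms: methylmagnesium bromide, C[Mg]Br
Why: Weinreb ketone synthesis, in which the chelated tetrahedral adduct stops at mono-addition and delivers the methyl group that becomes C2.

**Step 4**
Reactants: 5 (S)-but-3-ene-1,2-diol
Product: 6 (S)-3,4-bis[(triethylsilyl)oxy]but-1-ene
Conditions: TESCl, imidazole, DMF, 0 °C → rt
Reagents that add atoms: chlorotriethylsilane, CC[Si](Cl)(CC)CC
Why: Plain bis-silylation of the diol, which leaves the stereocentre untouched.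

**Step 5**
Reactants: 6 (S)-3,4-bis[(triethylsilyl)oxy]but-1-ene
Product: 7 (S)-2-[(triethylsilyl)oxy]but-3-enal
Conditions: (COCl)2, DMSO, CH2Cl2, −78 → −35 °C; iPr2NEt, −78 → 0 °C; used crude at once
Reagents that add atoms: none
Why: Swern oxidation applied to silyl ethers converts the primary triethylsilyl ether directly into the aldehyde while the secondary one is inert, and cold addition of the hindered base with immediate use should keep the C10 centre intact.

**Step 6**
Reactants: 4 (3Z)-3-methyl-5-[(triethylsilyl)oxy]pent-3-en-2-one; 7 (S)-2-[(triethylsilyl)oxy]but-3-enal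
Product: 9 (2Z,6R,7S)-6-hydroxy-3-methyl-1,7-bis[(triethylsilyl)oxy]nona-2,8-dien-4-one, via dicyclohexylboron enolate 8 (not isolated)
Conditions: (c-Hex)2BCl, Et3N, Et2O, −78 → 0 °C; 7, −78 → −20 °C; pH 7 buffer, MeOH, H2O2, 0 °C
Reagents that add atoms: none
Why: Boron-mediated aldol reaction of a methyl ketone, in which soft enolisation occurs only at the CH3 group and the enolate adds to the α-silyloxy aldehyde in the polar Felkin–Anh (1,2-anti) sense, so the (S)-C10 centre sets C1 as R.

**Step 7**
Reactants: 9 (2Z,6R,7S)-6-hydroxy-3-methyl-1,7-bis[(triethylsilyl)oxy]nona-2,8-dien-4-one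
Product: 10 (2Z,6R,7S)-6-[(tert-butyldimethylsilyl)oxy]-3-methyl-1,7-bis[(triethylsilyl)oxy]nona-2,8-dien-4-one
Conditions: TBSOTf, 2,6-lutidine, CH2Cl2, −78 °C
Reagents that add atoms: tert-butyldimethylsilyl trifluoromethanesulfonate, CC(C)(C)[Si](C)(C)OS(=O)(=O)C(F)(F)F
Why: Silylation with the triflate at low temperature protects the β-hydroxy ketone without retro-aldol or elimination and puts the most robust silyl group on C1.

**Step 8**
Reactants: 10 (2Z,6R,7S)-6-[(tert-butyldimethylsilyl)oxy]-3-methyl-1,7-bis[(triethylsilyl)oxy]nona-2,8-dien-4-one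
Product: 11 (2Z,4S,6R,7S)-6-[(tert-butyldimethylsilyl)oxy]-3-methyl-1,7-bis[(triethylsilyl)oxy]nona-2,8-dien-4-ol
Conditions: (R)-Me-CBS oxazaborolidine, catecholborane, toluene, −78 °C
Reagents that add atoms: none
Why: Corey–Bakshi–Shibata reduction, in which the α-methylalkenyl branch is the large and the CH2 branch the small substituent, so the (R)-catalyst should give 3S (1,3-syn to C1) by reagent control with clean 1,2-reduction.

**Step 9**
Reactants: 11 (2Z,4S,6R,7S)-6-[(tert-butyldimethylsilyl)oxy]-3-methyl-1,7-bis[(triethylsilyl)oxy]nona-2,8-dien-4-ol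
Product: 12 (2Z,4S,6R,7S)-6-[(tert-butyldimethylsilyl)oxy]-3-methyl-1,7-bis[(triethylsilyl)oxy]nona-2,8-dien-4-yl acetate
Conditions: Ac2O, pyridine, DMAP (cat.), CH2Cl2, 0 °C → rt
Reagents that add atoms: acetic anhydride, CC(=O)OC(C)=O
Why: Standard acylation of the only free hydroxyl installs the C3 acetate of the target.

**Step 10**
Reactants: 12 (2Z,4S,6R,7S)-6-[(tert-butyldimethylsilyl)oxy]-3-methyl-1,7-bis[(triethylsilyl)oxy]nona-2,8-dien-4-yl acetate
Product: 13 (2Z,4S,6R,7S)-4-acetoxy-6-[(tert-butyldimethylsilyl)oxy]-3-methyl-7-[(triethylsilyl)oxy]nona-2,8-dienal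
Conditions: (COCl)2, DMSO, CH2Cl2, −78 → −35 °C; iPr2NEt, −78 → −20 °C
Reagents that add atoms: none
Why: Swern oxidative desilylation again, in which only the primary allylic triethylsilyl ether at C6 reacts, the secondary silyl ethers and the acetate stay, and the (Z)-enal has no α-hydrogen through which to isomerise.

**Step 11**
Reactants: 13 (2Z,4S,6R,7S)-4-acetoxy-6-[(tert-butyldimethylsilyl)oxy]-3-methyl-7-[(triethylsilyl)oxy]nona-2,8-dienal; 14 prop-2-yn-1-yl acetate
Product: 16 (4S,5Z,7S,9R,10S)-7-acetoxy-9-[(tert-butyldimethylsilyl)oxy]-4-hydroxy-6-methyl-10-[(triethylsilyl)oxy]dodeca-5,11-dien-2-yn-1-yl acetate (numbered from C13; 6S in target numbering), via alkynyl(methyl)zinc 15 (not isolated)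
Conditions: ZnMe2, (R,R)-ProPhenol (20 mol %), Ph3PO (40 mol %), toluene, 0 °C
Reagents that add atoms: none
Why: Dinuclear-zinc ProPhenol-catalysed asymmetric alkynylation of an α,β-unsaturated aldehyde, in which the zinc acetylide adds to the Re face to set C6 as S and tolerates the acetates and silyl ethers.

**Step 12**
Reactants: 16 the (6S)-propargylic alcohol
Product: 17 the 4-methanesulfonate of 16 (6S)
Conditions: MsCl, Et3N, CH2Cl2, −78 °C; cold work-up, used at once
Reagents that add atoms: methanesulfonyl chloride, CS(=O)(=O)Cl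
Why: Sulfonylation at low temperature activates the only free hydroxyl with retention at C6, and the labile allylic-propargylic mesylate is carried on without storage.

**Step 13**
Reactants: 17 the (6S)-propargylic mesylate
Product: 18 (Ra,5Z,7S,9R,10S)-7-acetoxy-2-(acetoxymethyl)-9-[(tert-butyldimethylsilyl)oxy]-6-methyl-10-[(triethylsilyl)oxy]dodeca-2,3,5,11-tetraenoic acid
Conditions: Pd(PPh3)4 (5 mol %), CO (1 atm), 2,6-lutidine, THF–H2O, 0 °C; kept below 20 °C
Reagents that add atoms: carbon monoxide, [C-]#[O+]; water, O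
Why: Palladium-catalysed hydroxycarbonylation of a propargylic mesylate, in which zerovalent palladium displaces the mesylate by anti-SN2' attack at C11 and CO insertion with hydrolysis follows with retention, so the 6S centre becomes the (Ra) axis and C12 is installed while the mesylate ionises far faster than either acetate.

**Step 14**
Reactants: 18 the C10 triethylsilyl ether of the allenoic acid
Product: 19 (Ra,5Z,7S,9R,10S)-7-acetoxy-2-(acetoxymethyl)-9-[(tert-butyldimethylsilyl)oxy]-10-hydroxy-6-methyldodeca-2,3,5,11-tetraenoic acid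
Conditions: HF·pyridine, pyridine, THF, 0 °C
Reagents that add atoms: none
Why: Buffered fluoride desilylation cleaves the secondary triethylsilyl ether much faster than the hindered tert-butyldimethylsilyl ether at C1 and does not disturb the allenoic acid.

**Step 15**
Reactants: 19 the C10 allylic alcohol
Product: 20 (Ra,5Z,7S,9R)-7-acetoxy-2-(acetoxymethyl)-9-[(tert-butyldimethylsilyl)oxy]-6-methyl-10-oxododeca-2,3,5,11-tetraenoic acid
Conditions: Dess–Martin periodinane, CH2Cl2, 0 °C; used at once
Reagents that add atoms: none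
Why: Dess–Martin oxidation of the allylic alcohol under neutral conditions, placed after the carbonylation because the phosphine of step 13 would join a vinyl ketone and an allenoate.

**Step 16**
Reactants: 20 the acyclic (Ra)-allenoic acid vinyl ketone
Product: 23 10-oxo macrocycle as its C1 tert-butyldimethylsilyl ether (ten-membered ring C1–C10 fused at C6–C7 to the butenolide; 1R,3S,4Z,6R; C3 and C13 acetates), via butenolidyl-palladium bromide 21 (not isolated), via macrocyclic palladium enolate 22 (not isolated)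
Conditions: PdCl2(MeCN)2 (10 mol %), LiBr (4 equiv), MeCN, 0.002 M (slow addition of 20), 0 °C → rt
Reagents that add atoms: none
Why: Proposed new method: divalent palladium coordinates the C6=C7 bond of the allene, the carboxyl oxygen attacks C6 anti to the metal to give 21, the C7–Pd bond inserts the tethered vinyl ketone at C8 to give 22, and protonolysis by the HBr set free in the first event (bromide blocking beta-hydride loss) releases 23 and the catalyst, so the substrate is simply isomerised. The closest known reactions are PdCl2-catalysed cyclisations of 2,3-allenoic acids in which the butenolidyl-palladium is captured by an alkene, and halide-assisted conjugate addition of vinylpalladium species to enones ending in protonolysis; neither has been used to close a medium ring. The butenolide closes in a five-membered endo mode at the allene terminus and the carbocycle in a 10-endo-trig insertion at the terminal carbon of the enone. C6 is fixed by the allene axis alone, because the lactone oxygen arrives in the plane of the C11 substituents whichever face the metal takes, so the (Ra) axis gives 6R. The step needs the insertion to outrun protodepalladation of 21, bimolecular capture and the [1,5]-hydrogen shift of the (Z)-vinylallene; the (Z)-C4=C5 alkene and the flat butenolide turn the chain so that C8 lies near C7, high dilution removes the bimolecular path, and the absence of added acid keeps protonolysis of the sp2 C–Pd bond slow.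

**Step 17**
Reactants: 23 the 10-oxo macrocycle
Product: 24 10-methylene macrocycle (C1 tert-butyldimethylsilyl ether of the target)
Conditions: Zn, CH2Br2, TiCl4, THF–CH2Cl2, 0 °C → rt
Reagents that add atoms: dibromomethane, BrCBr
Why: Takai–Lombardo methylenation, whose non-basic zinc–titanium methylene reagent converts ketones but not esters or lactones and does not epimerise the α-silyloxy centre C1.

**Step 18**
Reactants: 24 the C1 silyl ether of the target
Product: 25 CNP0227830.1
Conditions: HF·pyridine, THF, 0 °C → rt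
Reagents that add atoms: none
Why: Acidic fluoride desilylation frees the C1 hydroxyl without acyl migration from C3 and leaves the acetates, the butenolide and the exocyclic alkene untouched.

**Compound list**

1 | 3-methylfuran-2(5H)-one | CC1=CCOC1=O | starting material
2 | (2Z)-4-hydroxy-N-methoxy-N,2-dimethylbut-2-enamide | CON(C)C(=O)/C(C)=C\CO | intermediate
3 | (2Z)-N-methoxy-N,2-dimethyl-4-[(triethylsilyl)oxy]but-2-enamide | CON(C)C(=O)/C(C)=C\CO[Si](CC)(CC)CC | intermediate
4 | (3Z)-3-methyl-5-[(triethylsilyl)oxy]pent-3-en-2-one | CC(=O)/C(C)=C\CO[Si](CC)(CC)CC | intermediate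
5 | (S)-but-3-ene-1,2-diol | C=C[C@H](O)CO | starting material
6 | (S)-3,4-bis[(triethylsilyl)oxy]but-1-ene | C=C[C@H](O[Si](CC)(CC)CC)CO[Si](CC)(CC)CC | intermediate
7 | (S)-2-[(triethylsilyl)oxy]but-3-enal | C=C[C@H](O[Si](CC)(CC)CC)C=O | intermediate
8 | dicyclohexylboron enolate of 4 (not isolated) | C=C(OB(C1CCCCC1)C1CCCCC1)/C(C)=C\CO[Si](CC)(CC)CC | intermediate
9 | (2Z,6R,7S)-6-hydroxy-3-methyl-1,7-bis[(triethylsilyl)oxy]nona-2,8-dien-4-one (1R,10S in target numbering) | C=C[C@H](O[Si](CC)(CC)CC)[C@H](O)CC(=O)/C(C)=C\CO[Si](CC)(CC)CC | intermediate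
10 | (2Z,6R,7S)-6-[(tert-butyldimethylsilyl)oxy]-3-methyl-1,7-bis[(triethylsilyl)oxy]nona-2,8-dien-4-one | C=C[C@H](O[Si](CC)(CC)CC)[C@H](O[Si](C)(C)C(C)(C)C)CC(=O)/C(C)=C\CO[Si](CC)(CC)CC | intermediate
11 | (2Z,4S,6R,7S)-6-[(tert-butyldimethylsilyl)oxy]-3-methyl-1,7-bis[(triethylsilyl)oxy]nona-2,8-dien-4-ol | C=C[C@H](O[Si](CC)(CC)CC)[C@H](O[Si](C)(C)C(C)(C)C)C[C@H](O)/C(C)=C\CO[Si](CC)(CC)CC | intermediate
12 | (2Z,4S,6R,7S)-6-[(tert-butyldimethylsilyl)oxy]-3-methyl-1,7-bis[(triethylsilyl)oxy]nona-2,8-dien-4-yl acetate | C=C[C@H](O[Si](CC)(CC)CC)[C@H](O[Si](C)(C)C(C)(C)C)C[C@H](OC(C)=O)/C(C)=C\CO[Si](CC)(CC)CC | intermediate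
13 | (2Z,4S,6R,7S)-4-acetoxy-6-[(tert-butyldimethylsilyl)oxy]-3-methyl-7-[(triethylsilyl)oxy]nona-2,8-dienal | C=C[C@H](O[Si](CC)(CC)CC)[C@H](O[Si](C)(C)C(C)(C)C)C[C@H](OC(C)=O)/C(C)=C\C=O | intermediate
14 | prop-2-yn-1-yl acetate | C#CCOC(C)=O | starting material
15 | [3-(acetyloxy)prop-1-yn-1-yl](methyl)zinc (not isolated) | C[Zn]C#CCOC(C)=O | intermediate
16 | (6S)-propargylic alcohol: (4S,5Z,7S,9R,10S)-7-acetoxy-9-[(tert-butyldimethylsilyl)oxy]-4-hydroxy-6-methyl-10-[(triethylsilyl)oxy]dodeca-5,11-dien-2-yn-1-yl acetate | C=C[C@H](O[Si](CC)(CC)CC)[C@H](O[Si](C)(C)C(C)(C)C)C[C@H](OC(C)=O)/C(C)=C\[C@H](O)C#CCOC(C)=O | intermediate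
17 | (6S)-propargylic mesylate (4-methanesulfonate of 16) | C=C[C@H](O[Si](CC)(CC)CC)[C@H](O[Si](C)(C)C(C)(C)C)C[C@H](OC(C)=O)/C(C)=C\[C@H](OS(C)(=O)=O)C#CCOC(C)=O | intermediate
18 | (Ra,5Z,7S,9R,10S)-7-acetoxy-2-(acetoxymethyl)-9-[(tert-butyldimethylsilyl)oxy]-6-methyl-10-[(triethylsilyl)oxy]dodeca-2,3,5,11-tetraenoic acid | C=C[C@H](O[Si](CC)(CC)CC)[C@H](O[Si](C)(C)C(C)(C)C)C[C@H](OC(C)=O)/C(C)=C\C([H])=[C@]=C(COC(C)=O)C(O)=O | intermediate
19 | (Ra,5Z,7S,9R,10S)-7-acetoxy-2-(acetoxymethyl)-9-[(tert-butyldimethylsilyl)oxy]-10-hydroxy-6-methyldodeca-2,3,5,11-tetraenoic acid | C=C[C@H](O)[C@H](O[Si](C)(C)C(C)(C)C)C[C@H](OC(C)=O)/C(C)=C\C([H])=[C@]=C(COC(C)=O)C(O)=O | intermediate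
20 | (Ra,5Z,7S,9R)-7-acetoxy-2-(acetoxymethyl)-9-[(tert-butyldimethylsilyl)oxy]-6-methyl-10-oxododeca-2,3,5,11-tetraenoic acid (key-step precursor) | C=CC(=O)[C@H](O[Si](C)(C)C(C)(C)C)C[C@H](OC(C)=O)/C(C)=C\C([H])=[C@]=C(COC(C)=O)C(O)=O | intermediate
21 | (6R)-butenolidyl-palladium bromide with Pd on C7, ligands omitted (not isolated) | C=CC(=O)[C@H](O[Si](C)(C)C(C)(C)C)C[C@H](OC(C)=O)/C(C)=C\[C@H]1OC(=O)C(COC(C)=O)=C1[Pd]Br | intermediate
22 | macrocyclic palladium enolate with Pd on C9, ligands omitted (not isolated) | O=C1C([Pd]Br)CC2=C(COC(C)=O)C(=O)O[C@@H]2/C=C(/C)[C@@H](OC(C)=O)C[C@H]1O[Si](C)(C)C(C)(C)C | intermediate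
23 | 10-oxo macrocycle, C1 tert-butyldimethylsilyl ether (1R,3S,4Z,6R) (key-step product) | O=C1CCC2=C(COC(C)=O)C(=O)O[C@@H]2/C=C(/C)[C@@H](OC(C)=O)C[C@H]1O[Si](C)(C)C(C)(C)C | intermediate
24 | 10-methylene macrocycle, C1 tert-butyldimethylsilyl ether of the target | C=C1CCC2=C(COC(C)=O)C(=O)O[C@@H]2/C=C(/C)[C@@H](OC(C)=O)C[C@H]1O[Si](C)(C)C(C)(C)C | intermediate
25 | CNP0227830.1 (1R,3S,4Z,6R) | C=C1CCC2=C(COC(C)=O)C(=O)O[C@@H]2/C=C(/C)[C@@H](OC(C)=O)C[C@H]1O | target

**Step count**

Total steps: 18. Longest linear sequence: 16 (steps 1–3 and 6–18 from 1); steps 4–5 form the two-step branch to aldehyde 7.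

**Steps most likely to fail, with fallbacks**

Step 16. The cascade may stall after lactonisation because protodepalladation outruns the ten-membered insertion, or the (Z)-vinylallene may undergo the [1,5]-hydrogen shift before it cyclises. The two bonds would then be made in separate known reactions, setting out from allenoic acid 18. Iodolactonisation with N-iodosuccinimide in MeCN at 0 °C transfers the axis to C6 in the same sense and should give the β-iodobutenolide F1. Hydroboration of the terminal C8=C9 alkene with 9-BBN in THF should give the C8 alkylborane F2, which is not isolated. An intramolecular B-alkyl Suzuki–Miyaura coupling (Pd(dppf)Cl2, AsPh3, K3PO4, DMF–THF–H2O, high dilution) would join C7 to C8 in the macrocyclic C10 triethylsilyl ether F3. HF·pyridine would free the C10 alcohol F4, and Dess–Martin oxidation brings the route back at ketone 23.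

Step 13. The doubly activated mesylate may ionise along the allyl manifold, the axis may erode through allenyl–propargyl palladium equilibration, or zerovalent palladium may ionise the C13 acetate a second time; the vinylallene may also rearrange thermally if the mixture warms. The stereo-defining substitution would then be handed to copper, setting out from mesylate 17. LiCuBr2 in THF at −40 → 0 °C should give, by anti-SN2' attack at C11, the (Ra)-bromoallene F5. Hydroxycarbonylation of its sp2 C–Br bond (Pd(PPh3)4, CO, iPr2NEt, THF–H2O, rt), with oxidative addition and insertion under retention, comes back at acid 18.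

Step 11. Facial selectivity may be poor on the (Z)-β,β-disubstituted enal, or slow addition may allow (Z) to (E) isomerisation and erode the C6 centre on which the axis depends. Setting out from enal 13, alkynylzinc 15 would be added with racemic ProPhenol to give the C6-epimeric alcohols F6. Dess–Martin oxidation would give the ynone F7, and Midland reduction with (S)-Alpine-Borane in THF at rt, in which the alkynyl group is the small substituent, should set 6S and come back at alcohol 16.

**Further compounds**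

F1 | step 16 | (6R)-β-iodobutenolide: 3-(acetoxymethyl)-4-iodofuran-2(5H)-one carrying at C5 the (Z)-alkenyl chain with 3-OAc, 1-OTBS, 10-OTES and the C8=C9 vinyl group | C=C[C@H](O[Si](CC)(CC)CC)[C@H](O[Si](C)(C)C(C)(C)C)C[C@H](OC(C)=O)/C(C)=C\[C@H]1OC(=O)C(COC(C)=O)=C1I
F2 | step 16 | C8 alkylborane of F1 (B-alkyl-9-borabicyclo[3.3.1]nonane, not isolated) | C(CB3C4CCCC3CCC4)[C@H](O[Si](CC)(CC)CC)[C@H](O[Si](C)(C)C(C)(C)C)C[C@H](OC(C)=O)/C(C)=C\[C@H]1OC(=O)C(COC(C)=O)=C1I
F3 | step 16 | macrocycle with C10 triethylsilyl ether and C1 tert-butyldimethylsilyl ether (1R,3S,4Z,6R,10S) | CC[Si](CC)(CC)O[C@H]1CCC2=C(COC(C)=O)C(=O)O[C@@H]2/C=C(/C)[C@@H](OC(C)=O)C[C@H]1O[Si](C)(C)C(C)(C)C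
F4 | step 16 | macrocyclic C10 alcohol, C1 tert-butyldimethylsilyl ether (10S) | O[C@H]1CCC2=C(COC(C)=O)C(=O)O[C@@H]2/C=C(/C)[C@@H](OC(C)=O)C[C@H]1O[Si](C)(C)C(C)(C)C
F5 | step 13 | (Ra)-bromoallene with bromine on C11 in place of the carboxyl group of 18 | C=C[C@H](O[Si](CC)(CC)CC)[C@H](O[Si](C)(C)C(C)(C)C)C[C@H](OC(C)=O)/C(C)=C\C([H])=[C@]=C(COC(C)=O)Br
F6 | step 11 | C6-epimeric mixture of propargylic alcohol 16 | C=C[C@H](O[Si](CC)(CC)CC)[C@H](O[Si](C)(C)C(C)(C)C)C[C@H](OC(C)=O)/C(C)=C\C(O)C#CCOC(C)=O
F7 | step 11 | C6 ynone (alkenyl alkynyl ketone) | C=C[C@H](O[Si](CC)(CC)CC)[C@H](O[Si](C)(C)C(C)(C)C)C[C@H](OC(C)=O)/C(C)=C\C(=O)C#CCOC(C)=O
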